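**Retrosynthetic overview**
- Labels: ring A is the butenolide (O1, C2=O, C3–OMe, C4–aryl, quaternary C5). Ring B is the catechol on C4. Rings C and D are the benzene and pyran rings of the chroman (primed numbers).
- Feature used: C2, C3, C4, C5, the CH2 on C5 and one extra carboxyl carbon form an unbranched six-carbon diene-diacid. These are the ring carbons of a 2-aryl-3-methoxy-4,5-dihydroxybenzoate cut between its two C–OH carbons, so the benzoate CO2Me, aryl and OMe fall on C5, C4 and C3 unchanged.
- Disconnections: CH2–C6' (decarboxylative aryl–alkyl coupling of a CH2CO2H arm with a chroman-6-ylzinc), O1–C5 (oxa-Michael lactonisation of the muconic acid), the C–C bond between the two phenolic carbons (intradiol cleavage), and the ring B–benzoate bond (Suzuki coupling).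
- Ring order: ring D is closed first in the chroman fragment (propargyl ether rearrangement), and C3' is then set by asymmetric epoxidation and hydride opening. A sacrificial benzene ring is then opened and ring A closed from it in one operation. Rings B and C come with the starting materials.

Key step: step 8

Assumption: the sense of induction of the squaramide in step 8 cannot be derived from precedent. Whichever pseudoenantiomer of the catalyst delivers the (R)-acid is taken.

**Step 1**
Reactants: 1 methyl gallate (methyl 3,4,5-trihydroxybenzoate)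
Product: 2 methyl 3,4-bis(benzyloxy)-5-hydroxybenzoate
Conditions: BnBr (2.0 equiv), K2CO3, DMF, 0 °C to rt
Reagents that add atoms: benzyl bromide, BrCc1ccccc1
Why: Williamson etherification with a limited amount of halide, in which the 4-OH para to the ester is the most acidic and reacts first, one of the two equivalent meta hydroxyls follows, and mono- and tribenzyl ethers are removed by chromatography.

**Step 2**
Reactants: 2 methyl 3,4-bis(benzyloxy)-5-hydroxybenzoate
Product: 3 methyl 4,5-bis(benzyloxy)-2-bromo-3-hydroxybenzoate
Conditions: NBS (1.0 equiv), iPr2NH (10 mol %), CH2Cl2, 0 °C, dark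
Reagents that add atoms: N-bromosuccinimide, O=C1CCC(=O)N1Br
Why: Electrophilic aromatic bromination in its amine-catalysed ortho-selective form, in which the N-bromoamine made from NBS and iPr2NH is hydrogen-bonded to the phenol and delivers bromine to the only free ortho carbon, which is also para to a benzyloxy group (the preference that turns isovanillin into 2-bromoisovanillin), whereas the other free carbon is screened by the in-plane benzyl ether and the ester.

**Step 3**
Reactants: 3 methyl 4,5-bis(benzyloxy)-2-bromo-3-hydroxybenzoate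
Product: 4 methyl 4,5-bis(benzyloxy)-2-bromo-3-methoxybenzoate
Conditions: MeI, K2CO3, DMF, rt
Reagents that add atoms: iodomethane, CI
Why: Williamson O-methylation of the only free phenol fixes the methoxy group next to the bromine, so that the future C3 substituent of ring A stands beside the future C4.

**Step 4**
Reactants: 5 4-bromobenzene-1,2-diol
Product: 6 4-bromo-1,2-bis(methoxymethoxy)benzene
Conditions: MOMCl, iPr2NEt, CH2Cl2, 0 °C to rt
Reagents that add atoms: chloromethyl methyl ether, COCCl
Why: O-alkylation of both phenols with an alpha-chloro ether gives acetals that survive base, palladium, hydrogenolysis, buffered peracid and organozinc reagents and are removed by acid at the end.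

**Step 5**
Reactants: 6 4-bromo-1,2-bis(methoxymethoxy)benzene
Product: 7 2-[3,4-bis(methoxymethoxy)phenyl]-4,4,5,5-tetramethyl-1,3,2-dioxaborolane
Conditions: B2pin2, Pd(dppf)Cl2 (3 mol %), KOAc, 1,4-dioxane, 90 °C
Reagents that add atoms: bis(pinacolato)diboron, CC1(C)OB(OC1(C)C)B1OC(C)(C)C(C)(C)O1
Why: Miyaura borylation by oxidative addition of the aryl bromide to zerovalent palladium, acetate-assisted transmetalation with B2pin2 and reductive elimination, none of which affects the MOM acetals.

**Step 6**
Reactants: 4 methyl 4,5-bis(benzyloxy)-2-bromo-3-methoxybenzoate; 7 2-[3,4-bis(methoxymethoxy)phenyl]-4,4,5,5-tetramethyl-1,3,2-dioxaborolane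
Product: 8 methyl 4,5-bis(benzyloxy)-2-[3,4-bis(methoxymethoxy)phenyl]-3-methoxybenzoate
Conditions: Pd(OAc)2 (5 mol %), SPhos (10 mol %), K3PO4, toluene/H2O, 90 °C
Reagents that add atoms: none
Why: Suzuki–Miyaura coupling in which the bulky electron-rich biarylphosphine allows oxidative addition and reductive elimination at a bromide flanked by CO2Me and OMe, while the boronate partner carries no ortho substituent.

**Step 7**
Reactants: 8 methyl 4,5-bis(benzyloxy)-2-[3,4-bis(methoxymethoxy)phenyl]-3-methoxybenzoate
Product: 9 methyl 2-[3,4-bis(methoxymethoxy)phenyl]-4,5-dihydroxy-3-methoxybenzoate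
Conditions: H2 (1 atm), 10% Pd/C, EtOAc/MeOH, rt
Reagents that add atoms: none
Why: Catalytic hydrogenolysis cleaves only the two benzylic C–O bonds, since MOM acetals, methyl ether, ester and biaryl are inert to H2 over Pd/C under neutral conditions, so the catechol is freed on the ring to be cut while ring B stays masked.

**Step 8**
Reactants: 9 methyl 2-[3,4-bis(methoxymethoxy)phenyl]-4,5-dihydroxy-3-methoxybenzoate
Product: 13 2-[(2R)-3-[3,4-bis(methoxymethoxy)phenyl]-4-methoxy-2-(methoxycarbonyl)-5-oxo-2,5-dihydrofuran-2-yl]acetic acid, via o-quinone 10 (not isolated), via muconic anhydride 11 (not isolated), via cis,cis-muconic acid 12 (not isolated)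
Conditions: (a) AcOOH (2.2 equiv, H2SO4-free), NaOAc, EtOAc, 0 °C; (b) cold wash at pH 3, solvent change to toluene/CH2Cl2; (c) N-[3,5-bis(trifluoromethyl)phenyl]squaramide derived from 9-amino-9-deoxy-epi-quinine or -epi-quinidine (20 mol %, the one that gives (R)-13 being chosen by trial), −20 °C
Reagents that add atoms: peracetic acid, CC(=O)OO
Why: Proposed new method: peracetic acid oxidises only the free catechol ring to o-quinone 10, a second equivalent adds to a quinone carbonyl and a Baeyer–Villiger-type acyl shift inserts oxygen between the two carbonyl carbons to give muconic anhydride 11, and the water released in the first oxidation opens 11 to cis,cis-muconic acid 12, in which OMe, aryl and CO2Me already stand in the order C3, C4, C5 of ring A. The closest known reactions are the peracid intradiol cleavage of catechols to cis,cis-muconic acids and the cycloisomerisation of 3-substituted muconic acids to 4,4-disubstituted muconolactones (the chemistry of the 3-carboxymuconate branch of the beta-ketoadipate pathway), both known only in racemic form outside enzymes, while bifunctional cinchona squaramides are known to steer intramolecular oxa-Michael additions of alcohols and phenols but not of a carboxylic acid onto an acrylic acid. Ring A closes by a 5-exo-trig oxa-Michael addition in which the carboxylate next to C(OMe), held cis to the ester-bearing alkene carbon by the former ring bond, attacks that carbon (beta to the free acrylic acid) to form O1–C5, and protonation of the resulting enediol at CH gives the CH2CO2H arm. C5 is the only new stereocentre and its face is to be chosen by the catalyst, whose quinuclidinium pairs with the attacking carboxylate while the squaramide N–H bonds hold the acceptor CO2H and the neighbouring CO2Me, so that one face of the diene is presented. Regioselectivity between the two possible gamma-lactones is needed, and closure of the other acid onto the aryl-bearing carbon would attack a tetrasubstituted carbon made electron-rich by the enol ether and the dialkoxyphenyl group and would break the aryl–C=C(OMe)–C=O conjugation, so 13 is favoured kinetically and, because the closure is reversible, also thermodynamically. Chemoselectivity rests on the MOM ethers, which leave ring B without a free phenol and therefore slow towards the peracid, and acetate buffering at 0 °C protects them and holds back uncatalysed closure.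

**Step 9**
Reactants: 13 2-[(2R)-3-[3,4-bis(methoxymethoxy)phenyl]-4-methoxy-2-(methoxycarbonyl)-5-oxo-2,5-dihydrofuran-2-yl]acetic acid
Product: 14 1,3-dioxoisoindolin-2-yl 2-[(2R)-3-[3,4-bis(methoxymethoxy)phenyl]-4-methoxy-2-(methoxycarbonyl)-5-oxo-2,5-dihydrofuran-2-yl]acetate
Conditions: N-hydroxyphthalimide, DIC, CH2Cl2, 0 °C to rt, no amine base
Reagents that add atoms: N-hydroxyphthalimide, O=C1c2ccccc2C(=O)N1O
Why: Carbodiimide esterification to the redox-active ester, run without amine base because the arm CH2 is now alpha to an activated ester and beta to the lactone oxygen, so that base could reopen ring A by retro-oxa-Michael elimination and erase C5.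

**Step 10**
Reactants: 15 4-bromophenol; 16 3-chloro-3-methylbut-1-yne
Product: 17 1-bromo-4-[(2-methylbut-3-yn-2-yl)oxy]benzene
Conditions: CuCl2·2H2O (1 mol %), DBU, MeCN, 0 °C
Reagents that add atoms: none
Why: Copper-catalysed propargylic O-alkylation, in which the tertiary propargylic chloride ionises through a copper acetylide and the phenoxide is captured at the tertiary carbon.

**Step 11**
Reactants: 17 1-bromo-4-[(2-methylbut-3-yn-2-yl)oxy]benzene
Product: 18 6-bromo-2,2-dimethyl-2H-chromene
Conditions: N,N-diethylaniline, 190 °C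
Reagents that add atoms: none
Why: Aromatic propargyl Claisen rearrangement followed by 1,5-hydrogen shift and oxa-6π electrocyclisation closes ring D, and the para bromine makes both ortho positions equivalent so that only the 6-bromo chromene can form.

**Step 12**
Reactants: 18 6-bromo-2,2-dimethyl-2H-chromene
Product: 19 (1aR,7bR)-6-bromo-2,2-dimethyl-1a,7b-dihydro-2H-oxireno[2,3-c]chromene, the (3R,4R)-3,4-epoxychroman
Conditions: aq NaOCl (pH 11.3), (R,R)-[N,N'-bis(3,5-di-tert-butylsalicylidene)cyclohexane-1,2-diaminato]MnCl (2 mol %), 4-phenylpyridine N-oxide (10 mol %), CH2Cl2, 0 °C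
Reagents that add atoms: sodium hypochlorite, [Na+].[O-]Cl
Why: Jacobsen–Katsuki epoxidation, for which aryl-conjugated cis-alkenes of the 2,2-dimethylchromene type are the best substrate class, the (R,R)-catalyst transferring oxygen by side-on approach to the face that gives the (3R,4R)-epoxide.

**Step 13**
Reactants: 19 (3R,4R)-6-bromo-3,4-epoxy-2,2-dimethylchroman
Product: 20 (3R)-6-bromo-2,2-dimethylchroman-3-ol
Conditions: LiAlH4, THF, 0 °C
Reagents that add atoms: none
Why: SN2 hydride opening of the epoxide at the benzylic and less hindered C4' (C3' is neopentyl-like next to CMe2) leaves the C3'–O bond and its (R) configuration untouched, and the aryl bromide is not reduced at 0 °C.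

**Step 14**
Reactants: 20 (3R)-6-bromo-2,2-dimethylchroman-3-ol
Product: 21 [(3R)-6-bromo-2,2-dimethylchroman-3-yl]oxy(tert-butyl)dimethylsilane
Conditions: TBSOTf, 2,6-lutidine, CH2Cl2, 0 °C
Reagents that add atoms: tert-butyldimethylsilyl triflate, CC(C)(C)[Si](C)(C)OS(=O)(=O)C(F)(F)F
Why: Silylation of the hindered secondary alcohol with the reactive silyl triflate masks the only acidic proton before metalation and does not involve the stereocentre.

**Step 15**
Reactants: 21 [(3R)-6-bromo-2,2-dimethylchroman-3-yl]oxy(tert-butyl)dimethylsilane; 14 the N-hydroxyphthalimide ester of acid 13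
Product: 24 methyl (2R)-3-[3,4-bis(methoxymethoxy)phenyl]-2-{[(3R)-3-(tert-butyldimethylsilyloxy)-2,2-dimethylchroman-6-yl]methyl}-4-methoxy-5-oxo-2,5-dihydrofuran-2-carboxylate, via aryllithium 22 (not isolated), via arylzinc chloride 23 (not isolated)
Conditions: 21 (3 equiv), n-BuLi, THF, −78 °C; ZnCl2, −78 °C to rt; then 14, NiCl2·glyme (40 mol %), 4,4'-di-tert-butyl-2,2'-bipyridine (80 mol %), THF/DMF, 0.3 M, rt
Reagents that add atoms: none
Why: Nickel-catalysed decarboxylative Negishi-type aryl–alkyl coupling of a redox-active ester, in which monovalent aryl-nickel transfers one electron to the phthalimide ester, CO2 and phthalimide anion are lost, the primary C5–CH2 radical is captured by divalent aryl-nickel and reductive elimination forms the CH2–C6' bond without touching either stereocentre, while the high nickel loading, the excess of 23 and the high concentration are chosen so that capture outruns 3-exo attack of the radical on C4 of ring A, and the weakly basic zinc reagent leaves lactone, esters and the acidic arm CH2 alone.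

**Step 16**
Reactants: 24 the fully protected coupling product
Product: 25 methyl (2R)-3-(3,4-dihydroxyphenyl)-2-{[(3R)-3-hydroxy-2,2-dimethyl-3,4-dihydro-2H-chromen-6-yl]methyl}-4-methoxy-5-oxo-2,5-dihydrofuran-2-carboxylate (CNP0289675.3)
Conditions: HCl (1.25 M in dry MeOH), N2, 40 °C
Reagents that add atoms: none
Why: Acid-catalysed acetal exchange and desilylation in methanol remove both MOM groups and the TBS ether in one operation, methanol makes any exchange at the methyl ester degenerate, no bond to C5 or C3' is broken, and the alpha-methoxy enoate is too electron-poor to be hydrolysed.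

**Compound list**
1 | methyl 3,4,5-trihydroxybenzoate (methyl gallate) | COC(=O)c1cc(O)c(O)c(O)c1 | starting material
2 | methyl 3,4-bis(benzyloxy)-5-hydroxybenzoate | COC(=O)c1cc(O)c(OCc2ccccc2)c(OCc2ccccc2)c1 | intermediate
3 | methyl 4,5-bis(benzyloxy)-2-bromo-3-hydroxybenzoate | COC(=O)c1cc(OCc2ccccc2)c(OCc2ccccc2)c(O)c1Br | intermediate
4 | methyl 4,5-bis(benzyloxy)-2-bromo-3-methoxybenzoate | COC(=O)c1cc(OCc2ccccc2)c(OCc2ccccc2)c(OC)c1Br | intermediate
5 | 4-bromobenzene-1,2-diol | Oc1ccc(Br)cc1O | starting material
6 | 4-bromo-1,2-bis(methoxymethoxy)benzene | COCOc1ccc(Br)cc1OCOC | intermediate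
7 | 2-[3,4-bis(methoxymethoxy)phenyl]-4,4,5,5-tetramethyl-1,3,2-dioxaborolane | COCOc1ccc(B2OC(C)(C)C(C)(C)O2)cc1OCOC | intermediate
8 | methyl 4,5-bis(benzyloxy)-2-[3,4-bis(methoxymethoxy)phenyl]-3-methoxybenzoate | COC(=O)c1cc(OCc2ccccc2)c(OCc2ccccc2)c(OC)c1-c1ccc(OCOC)c(OCOC)c1 | intermediate
9 | methyl 2-[3,4-bis(methoxymethoxy)phenyl]-4,5-dihydroxy-3-methoxybenzoate | COC(=O)c1cc(O)c(O)c(OC)c1-c1ccc(OCOC)c(OCOC)c1 | intermediate
10 | methyl 6-[3,4-bis(methoxymethoxy)phenyl]-5-methoxy-3,4-dioxocyclohexa-1,5-diene-1-carboxylate (o-quinone, not isolated) | COC(=O)C1=CC(=O)C(=O)C(OC)=C1c1ccc(OCOC)c(OCOC)c1 | intermediate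
11 | methyl 5-[3,4-bis(methoxymethoxy)phenyl]-6-methoxy-2,7-dioxo-2,7-dihydrooxepine-4-carboxylate (muconic anhydride, not isolated) | O=C1OC(=O)C(OC)=C(c2ccc(OCOC)c(OCOC)c2)C(C(=O)OC)=C1 | intermediate
12 | (2E,4E)-3-[3,4-bis(methoxymethoxy)phenyl]-2-methoxy-4-(methoxycarbonyl)hexa-2,4-dienedioic acid (chain carbons cis across both C=C, not isolated) | OC(=O)/C(OC)=C(c1ccc(OCOC)c(OCOC)c1)\C(C(=O)OC)=C/C(=O)O | intermediate
13 | 2-[(2R)-3-[3,4-bis(methoxymethoxy)phenyl]-4-methoxy-2-(methoxycarbonyl)-5-oxo-2,5-dihydrofuran-2-yl]acetic acid | COC(=O)[C@]1(CC(=O)O)OC(=O)C(OC)=C1c1ccc(OCOC)c(OCOC)c1 | intermediate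
14 | 1,3-dioxoisoindolin-2-yl 2-[(2R)-3-[3,4-bis(methoxymethoxy)phenyl]-4-methoxy-2-(methoxycarbonyl)-5-oxo-2,5-dihydrofuran-2-yl]acetate | COC(=O)[C@]1(CC(=O)ON2C(=O)c3ccccc3C2=O)OC(=O)C(OC)=C1c1ccc(OCOC)c(OCOC)c1 | intermediate
15 | 4-bromophenol | Oc1ccc(Br)cc1 | starting material
16 | 3-chloro-3-methylbut-1-yne | CC(C)(Cl)C#C | starting material
17 | 1-bromo-4-[(2-methylbut-3-yn-2-yl)oxy]benzene | C#CC(C)(C)Oc1ccc(Br)cc1 | intermediate
18 | 6-bromo-2,2-dimethyl-2H-chromene | CC1(C)C=Cc2cc(Br)ccc2O1 | intermediate
19 | (1aR,7bR)-6-bromo-2,2-dimethyl-1a,7b-dihydro-2H-oxireno[2,3-c]chromene | CC1(C)Oc2ccc(Br)cc2[C@H]2O[C@@H]12 | intermediate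
20 | (3R)-6-bromo-2,2-dimethylchroman-3-ol | Brc1ccc2c(c1)C[C@@H](O)C(C)(C)O2 | intermediate
21 | [(3R)-6-bromo-2,2-dimethylchroman-3-yl]oxy(tert-butyl)dimethylsilane | Brc1ccc2c(c1)C[C@@H](O[Si](C)(C)C(C)(C)C)C(C)(C)O2 | intermediate
22 | [(3R)-3-(tert-butyldimethylsilyloxy)-2,2-dimethylchroman-6-yl]lithium (not isolated) | [Li]c1ccc2c(c1)C[C@@H](O[Si](C)(C)C(C)(C)C)C(C)(C)O2 | intermediate
23 | [(3R)-3-(tert-butyldimethylsilyloxy)-2,2-dimethylchroman-6-yl]zinc chloride (not isolated) | Cl[Zn]c1ccc2c(c1)C[C@@H](O[Si](C)(C)C(C)(C)C)C(C)(C)O2 | intermediate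
24 | methyl (2R)-3-[3,4-bis(methoxymethoxy)phenyl]-2-{[(3R)-3-(tert-butyldimethylsilyloxy)-2,2-dimethylchroman-6-yl]methyl}-4-methoxy-5-oxo-2,5-dihydrofuran-2-carboxylate | COC(=O)[C@]1(Cc2ccc3c(c2)C[C@@H](O[Si](C)(C)C(C)(C)C)C(C)(C)O3)OC(=O)C(OC)=C1c1ccc(OCOC)c(OCOC)c1 | intermediate
25 | methyl (2R)-3-(3,4-dihydroxyphenyl)-2-{[(3R)-3-hydroxy-2,2-dimethyl-3,4-dihydro-2H-chromen-6-yl]methyl}-4-methoxy-5-oxo-2,5-dihydrofuran-2-carboxylate | COC(=O)[C@]1(Cc2ccc3c(c2)C[C@@H](O)C(C)(C)O3)OC(=O)C(OC)=C1c1ccc(O)c(O)c1 | target

**Step count**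
- Total step count: 16.
- Longest linear sequence: 9 steps (steps 1, 2, 3, 6, 7, 8, 9, 15, 16).

**Steps most likely to fail**

1. Step 8 (Proposed new method).
   - What may go wrong: acid 12 may close without the catalyst during the oxidation or the wash, so that C5 forms with little facial bias. The squaramide may also bind a diacid too weakly to discriminate the faces.
   - Fallback with known chemistry, from 9 back to 13: 9 is oxidised with AcOOH in AcOH at rt without catalyst and left until 12 has closed by itself. This should give racemic 2-[3-[3,4-bis(methoxymethoxy)phenyl]-4-methoxy-2-(methoxycarbonyl)-5-oxo-2,5-dihydrofuran-2-yl]acetic acid F1.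
   - The acid is crystallised with 1-phenylethylamine from 2-propanol/EtOAc to the less soluble 1-phenylethylammonium salt of the (R)-acid F2. The amine is taken as the single enantiomer that makes this salt the less soluble one.
   - Partition between cold dilute HCl and EtOAc returns 13. The acid left in the mother liquor is racemised with DBU through reversible retro-oxa-Michael opening and used again.

2. Step 15.
   - What may go wrong: the primary radical may add in 3-exo fashion to C4 of ring A and enlarge the ring by a 1,2-vinyl shift faster than nickel captures it.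
   - Fallback from 14 back to 24: 14 is irradiated (blue light, Ru(bpy)3Cl2, Hantzsch ester, CH2Cl2) with excess TEMPO, whose radical capture is near diffusion-controlled. This should give the alkoxyamine methyl (2S)-3-[3,4-bis(methoxymethoxy)phenyl]-4-methoxy-5-oxo-2-{[(2,2,6,6-tetramethylpiperidin-1-yl)oxy]methyl}-2,5-dihydrofuran-2-carboxylate F3. The descriptor changes only because CH2O outranks the ring carbon; the spatial arrangement is that of 13.
   - mCPBA (CH2Cl2, 0 °C) oxidises the nitrogen, and the N-oxide fragments to the aldehyde methyl (2S)-3-[3,4-bis(methoxymethoxy)phenyl]-2-formyl-4-methoxy-5-oxo-2,5-dihydrofuran-2-carboxylate F4.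
   - Arylzinc 23 is added to the aldehyde with MgCl2 as promoter (THF, 0 °C). This gives the benzylic alcohol methyl (2S)-3-[3,4-bis(methoxymethoxy)phenyl]-2-{[(3R)-3-(tert-butyldimethylsilyloxy)-2,2-dimethylchroman-6-yl](hydroxy)methyl}-4-methoxy-5-oxo-2,5-dihydrofuran-2-carboxylate F5 as both carbinol epimers.
   - Ionic hydrogenation (Et3SiH, TFA, CH2Cl2, −20 °C) through the para-alkoxybenzyl cation removes the hydroxyl and returns to 24. Any partly deprotected material converges in step 16.

3. Step 2.
   - What may go wrong: bromine may enter para to the free hydroxyl, next to the benzyl ether, instead of ortho to it.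
   - Fallback from 1 back to 4, exchanging which oxygen stays free: 1 is mono-O-methylated under borate protection of two neighbouring hydroxyls (borax, Me2SO4, NaOH, water) to methyl 3,4-dihydroxy-5-methoxybenzoate F6.
   - In this isomer the carbon para to the 3-hydroxyl is the one next to OMe, so the same para preference now places the halogen correctly (NBS, MeCN, 0 °C). This gives methyl 2-bromo-4,5-dihydroxy-3-methoxybenzoate F7.
   - Double benzylation (BnBr, K2CO3, DMF) returns to 4.

**Further compounds**
F1 | step 8 | racemic 2-[3-[3,4-bis(methoxymethoxy)phenyl]-4-methoxy-2-(methoxycarbonyl)-5-oxo-2,5-dihydrofuran-2-yl]acetic acid | COC(=O)C1(CC(=O)O)OC(=O)C(OC)=C1c1ccc(OCOC)c(OCOC)c1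
F2 | step 8 | 1-phenylethylammonium salt of the (R)-acid (one amine enantiomer, its stereocentre left unspecified in the SMILES) | COC(=O)[C@]1(CC(=O)[O-])OC(=O)C(OC)=C1c1ccc(OCOC)c(OCOC)c1.CC([NH3+])c1ccccc1
F3 | step 15 | methyl (2S)-3-[3,4-bis(methoxymethoxy)phenyl]-4-methoxy-5-oxo-2-{[(2,2,6,6-tetramethylpiperidin-1-yl)oxy]methyl}-2,5-dihydrofuran-2-carboxylate | COC(=O)[C@]1(CON2C(C)(C)CCCC2(C)C)OC(=O)C(OC)=C1c1ccc(OCOC)c(OCOC)c1
F4 | step 15 | methyl (2S)-3-[3,4-bis(methoxymethoxy)phenyl]-2-formyl-4-methoxy-5-oxo-2,5-dihydrofuran-2-carboxylate | COC(=O)[C@]1(C=O)OC(=O)C(OC)=C1c1ccc(OCOC)c(OCOC)c1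
F5 | step 15 | methyl (2S)-3-[3,4-bis(methoxymethoxy)phenyl]-2-{[(3R)-3-(tert-butyldimethylsilyloxy)-2,2-dimethylchroman-6-yl](hydroxy)methyl}-4-methoxy-5-oxo-2,5-dihydrofuran-2-carboxylate, both carbinol epimers | COC(=O)[C@]1(C(O)c2ccc3c(c2)C[C@@H](O[Si](C)(C)C(C)(C)C)C(C)(C)O3)OC(=O)C(OC)=C1c1ccc(OCOC)c(OCOC)c1
F6 | step 2 | methyl 3,4-dihydroxy-5-methoxybenzoate | COC(=O)c1cc(O)c(O)c(OC)c1
F7 | step 2 | methyl 2-bromo-4,5-dihydroxy-3-methoxybenzoate | COC(=O)c1cc(O)c(O)c(OC)c1Br
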